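**Plan**

- Retrosynthesis: the angelate ester at O9 is cut first, then the ring bond C9–C10. The cyclohexane (C5–C10) carries at C10 a quaternary carbon with methyl C14 and vinyl C1=C2 next to the C9 carbinol, which is the pattern left by γ-attack of a γ,γ-disubstituted allylmetal (C2–C1=C10) on a C9 aldehyde.
- The open-chain bromo aldehyde is cut further at O6–C12 (oxidative lactonisation), C4=C3 (ketone methylenation), C5–C6 (syn-aldol) and C7–C11 (vinylmetal addition to a ketone).
- Forward: an L-erythrulose-derived C6–C9 ketone takes up the C11–C13 vinyl unit, C6 becomes an aldehyde, and the aldol joins the C4/C5/C10/C1/C2 imide. The γ-lactone ring is closed first, the carbocycle second by the allylchromium step, and the angelate is put on last.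
- Stereochemistry: C8 from L-erythrulose; C7 by chelation-controlled addition; C5 and C6 from (S)-4-benzyloxazolidin-2-one; the E-C10=C1 alkene from syn-carboalumination; C9 and C10 from the chair transition state of the ring closure.

Key step: step 24

Remark: elemane numbering is used (ring C5–C10; methyl C14 and vinyl C1=C2 on C10; isopropenyl C4(=C3)C15 on C5; lactone O6–C12(=O)–C11(=C13)–C7). The SMILES reads as 5S,6S,7S,8S,9R,10S; in the open chain O6 is anti to the isopropenyl group and syn to the C10 branch, so the aldol is run with C4 as acyl carbon and the C10 unit as α-substituent.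

**Route**

Step 1
Reactants: 1 L-erythrulose
Product: 2 3,4-O-isopropylidene-L-erythrulose
Conditions: Me2C(OMe)2, CSA (cat.), acetone, rt
Reagents that add atoms: 2,2-dimethoxypropane, COC(C)(C)OC
Why: Acid-catalysed transacetalisation should tie the terminal 3,4-diol into the five-membered dioxolane and leave the primary α-hydroxy ketone free, with C8 (S) taken from the chiral pool.

Step 2
Reactants: 2 3,4-O-isopropylidene-L-erythrulose
Product: 3 (S)-1-(2,2-dimethyl-1,3-dioxolan-4-yl)-2-(triethylsilyloxy)ethan-1-one (C6 OTES, C7 ketone, C8/C9 acetonide)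
Conditions: Et3SiCl, imidazole, CH2Cl2, 0 °C
Reagents that add atoms: chlorotriethylsilane, CC[Si](Cl)(CC)CC
Why: Silylation of the only free hydroxyl gives a non-chelating O6 substituent that can later be oxidised directly to the aldehyde.

Step 3
Reactants: 4 2-bromoprop-2-en-1-ol
Product: 5 (2-bromoprop-2-en-1-yloxy)(tert-butyl)dimethylsilane
Conditions: t-BuMe2SiCl, imidazole, CH2Cl2, rt
Reagents that add atoms: tert-butyldimethylsilyl chloride, CC(C)(C)[Si](C)(C)Cl
Why: Standard silyl ether formation masks the C12 hydroxyl of the C11–C13 unit before halogen–metal exchange.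

Step 4
Reactants: 5 (2-bromoprop-2-en-1-yloxy)(tert-butyl)dimethylsilane, 3 silylated erythrulose acetonide
Product: 8 tertiary alcohol (7R 8S) carrying C6 OTES and C12 OTBS, via vinyllithium 6 (not isolated), via vinylmagnesium bromide 7 (not isolated)
Conditions: t-BuLi (2 equiv), Et2O, −78 °C; MgBr2·OEt2; then 3, −78 → −40 °C
Reagents that add atoms: none
Why: Bromine–lithium exchange and transmetalation give a vinyl Grignard reagent whose magnesium bridges the ketone oxygen and the dioxolane oxygen on C8 (Cram chelate, the silylated O6 does not compete), so 1,2-addition should occur anti to C9 and set C7 as 7R.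

Step 5
Reactants: 8 tertiary alcohol
Product: 9 6,7-bis(triethylsilyl) ether (7R, 8S)
Conditions: Et3SiOTf, 2,6-lutidine, CH2Cl2, −78 → 0 °C
Reagents that add atoms: triethylsilyl trifluoromethanesulfonate, CC[Si](CC)(CC)OS(=O)(=O)C(F)(F)F
Why: Silyl triflate silylation of the hindered tertiary alcohol masks O7 and also converges any material in which the TES group had moved from O6 to O7.

Step 6
Reactants: 9 bis(triethylsilyl) ether
Product: 10 (2S)-3-[(tert-butyldimethylsilyloxy)methyl]-2-[(4S)-2,2-dimethyl-1,3-dioxolan-4-yl]-2-(triethylsilyloxy)but-3-enal (C6 aldehyde)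
Conditions: (COCl)2, DMSO, CH2Cl2, −78 → −30 °C; Et3N, −78 → 0 °C
Reagents that add atoms: none
Why: Under Swern conditions the activated sulfoxide cleaves and oxidises a primary triethylsilyl ether in one operation, while the tertiary TES ether and the TBS ether stay in place.

Step 7
Reactants: 11 tert-butyl(but-3-yn-1-yloxy)dimethylsilane
Product: 14 (E)-5-(tert-butyldimethylsilyloxy)-3-methylpent-2-en-1-ol, via alkenylalane 12 (not isolated), via lithium alkenylaluminate 13 (not isolated)
Conditions: AlMe3, Cp2ZrCl2 (cat.), CH2Cl2, 0 °C → rt; n-BuLi, THF, −78 °C; (CH2O)n, −78 °C → rt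
Reagents that add atoms: trimethylaluminium, C[Al](C)C; formaldehyde (as paraformaldehyde), C=O
Why: Negishi zirconium-catalysed carboalumination adds methyl and aluminium syn across the terminal alkyne, and hydroxymethylation of the aluminate with retention fixes the E geometry of the future C10=C1 bond.

Step 8
Reactants: 14 (E)-5-(tert-butyldimethylsilyloxy)-3-methylpent-2-en-1-ol
Product: 15 tert-butyl{[(E)-5-(4-methoxybenzyloxy)-3-methylpent-3-en-1-yl]oxy}dimethylsilane
Conditions: NaH, 4-MeOC6H4CH2Cl, Bu4NI (cat.), THF/DMF, 0 °C → rt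
Reagents that add atoms: 4-methoxybenzyl chloride, COc1ccc(CCl)cc1
Why: Williamson etherification puts an oxidatively removable group on the C2 oxygen that survives the organometallic steps to come.

Step 9
Reactants: 15 PMB/TBS diether
Product: 16 (E)-5-(4-methoxybenzyloxy)-3-methylpent-3-en-1-ol
Conditions: Bu4NF, THF, 0 °C → rt
Reagents that add atoms: none
Why: Fluoride-mediated desilylation frees the homoallylic alcohol and leaves the PMB ether untouched.

Step 10
Reactants: 16 (E)-5-(4-methoxybenzyloxy)-3-methylpent-3-en-1-ol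
Product: 18 (E)-5-(4-methoxybenzyloxy)-3-methylpent-3-enoic acid, via aldehyde 17 (not isolated)
Conditions: TEMPO (cat.), PhI(OAc)2, MeCN/H2O, rt
Reagents that add atoms: water, O
Why: TEMPO-catalysed oxidation takes the primary alcohol through the aldehyde hydrate to the acid under near-neutral conditions, which should keep the β,γ-alkene out of conjugation and the PMB ether intact.

Step 11
Reactants: 18 (E)-5-(4-methoxybenzyloxy)-3-methylpent-3-enoic acid, 19 (S)-4-benzyl-1,3-oxazolidin-2-one
Product: 21 (S)-4-benzyl-3-[(E)-5-(4-methoxybenzyloxy)-3-methylpent-3-enoyl]-1,3-oxazolidin-2-one, via mixed pivalic anhydride 20 (not isolated)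
Conditions: t-BuCOCl, Et3N, THF, −20 °C; then LiCl, 19, −20 °C → rt
Reagents that add atoms: none
Why: N-Acylation of the oxazolidinone through the mixed pivalic anhydride with LiCl activation avoids strong base and so keeps the β,γ-unsaturated acyl group deconjugated.

Step 12
Reactants: 21 β,γ-unsaturated imide, 10 C6 aldehyde
Product: 23 syn-aldol adduct (5S 6S 7R 8S) bearing free C6 hydroxyl, via dibutylboron dienolate 22 (not isolated)
Conditions: Bu2BOTf, Et3N, CH2Cl2, −78 → 0 °C; 10, −78 → 0 °C; then H2O2, MeOH, pH 7 buffer, 0 °C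
Reagents that add atoms: none
Why: Evans syn-aldol reaction: the Z-boron dienolate reacts at its α-carbon C5 through a Zimmerman–Traxler chair in which the benzyl group of the (S)-auxiliary shields one enolate face, which should set 5S and 6S with the E alkene unchanged.

Step 13
Reactants: 23 syn-aldol adduct
Product: 24 N-methoxy-N-methylamide at C4 (5S, 6S, 7R, 8S)
Conditions: MeONHMe·HCl, AlMe3, CH2Cl2, −20 → 0 °C
Reagents that add atoms: N,O-dimethylhydroxylamine hydrochloride, CNOC.Cl
Why: Aluminium amide transamidation, assisted by the free β-hydroxyl, releases the auxiliary and gives the Weinreb amide without touching C5.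

Step 14
Reactants: 24 Weinreb amide
Product: 25 6-O-triethylsilyl Weinreb amide (5S, 6S, 7S, 8S)
Conditions: Et3SiOTf, 2,6-lutidine, CH2Cl2, −78 → 0 °C
Reagents that add atoms: triethylsilyl trifluoromethanesulfonate, CC[Si](CC)(CC)OS(=O)(=O)C(F)(F)F
Why: Silylation of the C6 hydroxyl removes the retro-aldol pathway from the ketone stage that follows.

Step 15
Reactants: 25 silylated Weinreb amide
Product: 26 C4 methyl ketone (5S, 6S, 7S, 8S)
Conditions: MeMgBr, THF, −20 → 0 °C
Reagents that add atoms: methylmagnesium bromide, C[Mg]Br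
Why: Weinreb ketone synthesis: the chelated tetrahedral intermediate stops at mono-addition and frees the enolisable β,γ-unsaturated ketone only on quench.

Step 16
Reactants: 26 methyl ketone
Product: 27 C4 isopropenyl compound (5S, 6S, 7S, 8S)
Conditions: Cp2TiMe2, toluene, 70 °C
Reagents that add atoms: dimethyltitanocene (Cp2TiMe2), C[Ti+2]C.c1cc[cH-]c1.c1cc[cH-]c1
Why: Petasis methylenation with a non-basic titanium carbene should turn the hindered ketone into the isopropenyl group without epimerising or conjugating the doubly allylic C5 centre.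

Step 17
Reactants: 27 isopropenyl compound
Product: 28 6,7,12-triol (5S, 6S, 7R, 8S)
Conditions: Bu4NF, THF, 0 °C → rt
Reagents that add atoms: none
Why: Global fluoride desilylation removes the two TES ethers and the TBS ether and leaves the acetonide and the PMB ether.

Step 18
Reactants: 28 6,7,12-triol
Product: 31 α-methylene-γ-lactone bearing free C7 hydroxyl (5S 6S 7R 8S), via hydroxy enal 29 (not isolated), via lactol 30 (not isolated)
Conditions: TEMPO (cat.), PhI(OAc)2, CH2Cl2, rt
Reagents that add atoms: none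
Why: TEMPO-catalysed oxidative lactonisation: the primary allylic C12 alcohol is oxidised to the enal, which closes with O6 to the five-membered lactol and is oxidised again, the secondary and tertiary hydroxyls being too slow to compete.

Step 19
Reactants: 31 lactone acetonide
Product: 32 lactone 7,8,9-triol (5S, 6S, 7S, 8S)
Conditions: AcOH/H2O (4:1), 40 °C
Reagents that add atoms: none
Why: Mild acid hydrolysis of the terminal acetonide is compatible with the α-methylene lactone, the PMB ether and the alkenes, and the triol is carried on at once to limit acyl migration to O8.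

Step 20
Reactants: 32 lactone triol
Product: 33 7,8,9-tris(triethylsilyl) ether (5S, 6S, 7R, 8S)
Conditions: Et3SiOTf, 2,6-lutidine, CH2Cl2, −78 → 0 °C
Reagents that add atoms: triethylsilyl trifluoromethanesulfonate, CC[Si](CC)(CC)OS(=O)(=O)C(F)(F)F
Why: Exhaustive silylation with the silyl triflate caps the primary, secondary and tertiary hydroxyls in one step.

Step 21
Reactants: 33 tris(triethylsilyl) ether
Product: 34 C9 aldehyde with 7,8-bis(triethylsilyloxy) groups and C2 OPMB (5S, 6S, 7R, 8R)
Conditions: (COCl)2, DMSO, CH2Cl2, −78 → −30 °C; Et3N, −78 → 0 °C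
Reagents that add atoms: none
Why: Swern oxidation again converts only the primary triethylsilyl ether into the aldehyde, the secondary and tertiary TES ethers being too hindered to react.

Step 22
Reactants: 34 C9 aldehyde PMB ether
Product: 35 C2 allylic alcohol with C9 aldehyde (5S, 6S, 7R, 8R)
Conditions: DDQ, CH2Cl2/pH 7 buffer, 0 °C
Reagents that add atoms: none
Why: Oxidative cleavage of the electron-rich PMB ether by DDQ frees the allylic alcohol under buffered conditions that spare the aldehyde, the silyl ethers and the lactone.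

Step 23
Reactants: 35 hydroxy aldehyde
Product: 37 (E)-allylic bromide with C9 aldehyde (5S 6S 7R 8R), via allylic mesylate 36 (not isolated)
Conditions: MsCl, Et3N, THF, −40 °C; then LiBr, −40 → 0 °C
Reagents that add atoms: lithium bromide, [Li+].[Br-]
Why: Mesylation and SN2 displacement by bromide at the primary allylic carbon keep the E geometry and tolerate the aldehyde, and the sensitive bromide is used at once.

Step 24
Reactants: 37 (E)-allylic bromide with C9 aldehyde
Product: 39 7,8-bis-O-triethylsilyl elemanolide with free C9 hydroxyl (5S 6S 7R 8S 9R 10S), via allylchromium dichloride 38 (not isolated)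
Conditions: CrCl2 (8 equiv), THF, rt, slow addition, 0.005 M
Reagents that add atoms: none
Why: Two equivalents of divalent chromium reduce the C2–Br bond to the allyl species 38 of trivalent chromium, which binds the C9 aldehyde oxygen and delivers its γ-carbon C10 through a closed six-membered Zimmerman–Traxler chair with allylic transposition; this is the Nozaki–Hiyama–Kishi allylation in its intramolecular form. The cyclohexane C5–C10 closes 6-exo-trig at the aldehyde, whereas α-attack through C2 would need an eight-membered ring. C9 is set by the chair: the E alkene places C5 equatorial and the C10 methyl axial, C8 sits equatorial on the aldehyde carbon, so O9 ends cis to the methyl and trans to the new vinyl group (9R). C10 (10S) is set by the existing C5 centre, whose isopropenyl group takes the equatorial position of the forming carbocycle, which is fused in a trans-decalin-like way to the chromium chair. The step needs γ-selectivity and aldehyde chemoselectivity: the first follows from the ring sizes and from the cis arrangement of the two arms on the preformed lactone, the second from the low basicity and carbonyl selectivity of allylchromium reagents, which should leave the α-methylene lactone and the silyl ethers untouched.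

Step 25
Reactants: 39 cyclised C9 alcohol, 40 angelic acid
Product: 42 9-O-angeloyl-7,8-bis-O-triethylsilyl elemanolide, via mixed anhydride 41 (not isolated)
Conditions: 2,4,6-Cl3C6H2COCl, Et3N, toluene, rt; then 39, 80 °C
Reagents that add atoms: none
Why: Yamaguchi esterification through the mixed trichlorobenzoic anhydride, run without a nucleophilic catalyst, should acylate the only free hydroxyl and avoid isomerisation of the angelate to the tiglate.

Step 26
Reactants: 42 angelate bis(triethylsilyl) ether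
Product: 43 CNP0114166.3 (5S, 6S, 7S, 8S, 9R, 10S)
Conditions: HF·pyridine, pyridine, THF, 0 °C → rt
Reagents that add atoms: none
Why: Buffered acidic fluoride desilylation removes the secondary and the tertiary TES ether without base, so no acyl migration of the angelate and no addition to the α-methylene lactone is expected.

**Compound list**

1 | L-erythrulose, (S)-1,3,4-trihydroxybutan-2-one | OCC(=O)[C@@H](O)CO | starting material
2 | 3,4-O-isopropylidene-L-erythrulose, (S)-1-(2,2-dimethyl-1,3-dioxolan-4-yl)-2-hydroxyethan-1-one | OCC(=O)[C@@H]1COC(C)(C)O1 | intermediate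
3 | (S)-1-(2,2-dimethyl-1,3-dioxolan-4-yl)-2-(triethylsilyloxy)ethan-1-one | CC[Si](CC)(CC)OCC(=O)[C@@H]1COC(C)(C)O1 | intermediate
4 | 2-bromoprop-2-en-1-ol | C=C(Br)CO | starting material
5 | (2-bromoprop-2-en-1-yloxy)(tert-butyl)dimethylsilane | C=C(Br)CO[Si](C)(C)C(C)(C)C | intermediate
6 | [3-(tert-butyldimethylsilyloxy)prop-1-en-2-yl]lithium (not isolated) | [Li]C(=C)CO[Si](C)(C)C(C)(C)C | intermediate
7 | [3-(tert-butyldimethylsilyloxy)prop-1-en-2-yl]magnesium bromide (not isolated) | Br[Mg]C(=C)CO[Si](C)(C)C(C)(C)C | intermediate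
8 | (2R)-3-[(tert-butyldimethylsilyloxy)methyl]-2-[(4S)-2,2-dimethyl-1,3-dioxolan-4-yl]-1-(triethylsilyloxy)but-3-en-2-ol (7R,8S) | C=C(CO[Si](C)(C)C(C)(C)C)[C@](CO[Si](CC)(CC)CC)(O)[C@@H]1COC(C)(C)O1 | intermediate
9 | tert-butyl{[(3R)-3-[(4S)-2,2-dimethyl-1,3-dioxolan-4-yl]-2-methylidene-3,4-bis(triethylsilyloxy)butyl]oxy}dimethylsilane (7R,8S) | C=C(CO[Si](C)(C)C(C)(C)C)[C@](CO[Si](CC)(CC)CC)(O[Si](CC)(CC)CC)[C@@H]1COC(C)(C)O1 | intermediate
10 | (2S)-3-[(tert-butyldimethylsilyloxy)methyl]-2-[(4S)-2,2-dimethyl-1,3-dioxolan-4-yl]-2-(triethylsilyloxy)but-3-enal (7S,8S) | C=C(CO[Si](C)(C)C(C)(C)C)[C@](C=O)(O[Si](CC)(CC)CC)[C@@H]1COC(C)(C)O1 | intermediate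
11 | tert-butyl(but-3-yn-1-yloxy)dimethylsilane | C#CCCO[Si](C)(C)C(C)(C)C | starting material
12 | [(E)-4-(tert-butyldimethylsilyloxy)-2-methylbut-1-en-1-yl]dimethylaluminium (not isolated) | C[Al](C)/C=C(\C)CCO[Si](C)(C)C(C)(C)C | intermediate
13 | lithium butyl[(E)-4-(tert-butyldimethylsilyloxy)-2-methylbut-1-en-1-yl]dimethylaluminate (not isolated) | [Li+].CCCC[Al-](C)(C)/C=C(\C)CCO[Si](C)(C)C(C)(C)C | intermediate
14 | (E)-5-(tert-butyldimethylsilyloxy)-3-methylpent-2-en-1-ol | OC/C=C(\C)CCO[Si](C)(C)C(C)(C)C | intermediate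
15 | tert-butyl{[(E)-5-(4-methoxybenzyloxy)-3-methylpent-3-en-1-yl]oxy}dimethylsilane | COc1ccc(COC/C=C(\C)CCO[Si](C)(C)C(C)(C)C)cc1 | intermediate
16 | (E)-5-(4-methoxybenzyloxy)-3-methylpent-3-en-1-ol | COc1ccc(COC/C=C(\C)CCO)cc1 | intermediate
17 | (E)-5-(4-methoxybenzyloxy)-3-methylpent-3-enal (not isolated) | COc1ccc(COC/C=C(\C)CC=O)cc1 | intermediate
18 | (E)-5-(4-methoxybenzyloxy)-3-methylpent-3-enoic acid | COc1ccc(COC/C=C(\C)CC(=O)O)cc1 | intermediate
19 | (S)-4-benzyl-1,3-oxazolidin-2-one | O=C1N[C@@H](Cc2ccccc2)CO1 | starting material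
20 | (E)-5-(4-methoxybenzyloxy)-3-methylpent-3-enoic pivalic anhydride (not isolated) | COc1ccc(COC/C=C(\C)CC(=O)OC(=O)C(C)(C)C)cc1 | intermediate
21 | (S)-4-benzyl-3-[(E)-5-(4-methoxybenzyloxy)-3-methylpent-3-enoyl]-1,3-oxazolidin-2-one | COc1ccc(COC/C=C(\C)CC(=O)N2[C@@H](Cc3ccccc3)COC2=O)cc1 | intermediate
22 | dibutylboron (Z)-dienolate of 21 (not isolated) | CCCCB(CCCC)O/C(=C\C(C)=C\COCc1ccc(OC)cc1)N1[C@@H](Cc2ccccc2)COC1=O | intermediate
23 | syn-aldol adduct: (4S)-4-benzyl-3-acyl-1,3-oxazolidin-2-one with acyl chain C4(=O)–C5H[(E)-C10(CH3)=C1H–C2H2OPMB]–C6H(OH)–C7(OSiEt3)[C11(=C13H2)–C12H2OTBS]–[(4S)-2,2-dimethyl-1,3-dioxolan-4-yl]; 5S,6S,7R,8S | COc1ccc(COC/C=C(\C)[C@H](C(=O)N2[C@@H](Cc3ccccc3)COC2=O)[C@H](O)[C@](O[Si](CC)(CC)CC)(C(=C)CO[Si](C)(C)C(C)(C)C)[C@@H]2COC(C)(C)O2)cc1 | intermediate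
24 | Weinreb amide: N-methoxy-N-methylamide at C4 in place of the oxazolidinone of 23; 5S,6S,7R,8S | COc1ccc(COC/C=C(\C)[C@H](C(=O)N(C)OC)[C@H](O)[C@](O[Si](CC)(CC)CC)(C(=C)CO[Si](C)(C)C(C)(C)C)[C@@H]2COC(C)(C)O2)cc1 | intermediate
25 | 6-O-triethylsilyl ether of 24; 5S,6S,7S,8S | COc1ccc(COC/C=C(\C)[C@H](C(=O)N(C)OC)[C@H](O[Si](CC)(CC)CC)[C@](O[Si](CC)(CC)CC)(C(=C)CO[Si](C)(C)C(C)(C)C)[C@@H]2COC(C)(C)O2)cc1 | intermediate
26 | methyl ketone: C4 acetyl in place of the amide of 25; 5S,6S,7S,8S | COc1ccc(COC/C=C(\C)[C@H](C(C)=O)[C@H](O[Si](CC)(CC)CC)[C@](O[Si](CC)(CC)CC)(C(=C)CO[Si](C)(C)C(C)(C)C)[C@@H]2COC(C)(C)O2)cc1 | intermediate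
27 | C4 isopropenyl compound: C4(=C3H2)C15H3 in place of the acetyl group of 26; 5S,6S,7S,8S | COc1ccc(COC/C=C(\C)[C@H](C(C)=C)[C@H](O[Si](CC)(CC)CC)[C@](O[Si](CC)(CC)CC)(C(=C)CO[Si](C)(C)C(C)(C)C)[C@@H]2COC(C)(C)O2)cc1 | intermediate
28 | 6,7,12-triol from 27 (C2 OPMB and 8,9-acetonide kept); 5S,6S,7R,8S | COc1ccc(COC/C=C(\C)[C@H](C(C)=C)[C@H](O)[C@](O)(C(=C)CO)[C@@H]2COC(C)(C)O2)cc1 | intermediate
29 | C12 aldehyde (2-substituted acrolein) of 28 (not isolated) | COc1ccc(COC/C=C(\C)[C@H](C(C)=C)[C@H](O)[C@](O)(C(=C)C=O)[C@@H]2COC(C)(C)O2)cc1 | intermediate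
30 | γ-lactol O6–C12H(OH) of 29, mixture at C12 (not isolated) | COc1ccc(COC/C=C(\C)[C@H](C(C)=C)[C@@H]2OC(O)C(=C)[C@]2(O)[C@@H]3COC(C)(C)O3)cc1 | intermediate
31 | α-methylene-γ-lactone (O6–C12(=O)–C11(=C13H2)–C7) with free C7 hydroxyl, 8,9-acetonide and C2 OPMB; 5S,6S,7R,8S | COc1ccc(COC/C=C(\C)[C@H](C(C)=C)[C@@H]2OC(=O)C(=C)[C@]2(O)[C@@H]3COC(C)(C)O3)cc1 | intermediate
32 | 7,8,9-triol of lactone 31; 5S,6S,7S,8S | COc1ccc(COC/C=C(\C)[C@H](C(C)=C)[C@@H]2OC(=O)C(=C)[C@]2(O)[C@@H](O)CO)cc1 | intermediate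
33 | 7,8,9-tris(triethylsilyl) ether of 32; 5S,6S,7R,8S | COc1ccc(COC/C=C(\C)[C@H](C(C)=C)[C@@H]2OC(=O)C(=C)[C@]2(O[Si](CC)(CC)CC)[C@@H](O[Si](CC)(CC)CC)CO[Si](CC)(CC)CC)cc1 | intermediate
34 | C9 aldehyde with 7,8-bis(triethylsilyloxy) groups and C2 OPMB; 5S,6S,7R,8R | COc1ccc(COC/C=C(\C)[C@H](C(C)=C)[C@@H]2OC(=O)C(=C)[C@]2(O[Si](CC)(CC)CC)[C@@H](O[Si](CC)(CC)CC)C=O)cc1 | intermediate
35 | C2 allylic alcohol with C9 aldehyde; 5S,6S,7R,8R | OC/C=C(\C)[C@H](C(C)=C)[C@@H]1OC(=O)C(=C)[C@]1(O[Si](CC)(CC)CC)[C@@H](O[Si](CC)(CC)CC)C=O | intermediate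
36 | C2 methanesulfonate of 35 (not isolated) | CS(=O)(=O)OC/C=C(\C)[C@H](C(C)=C)[C@@H]1OC(=O)C(=C)[C@]1(O[Si](CC)(CC)CC)[C@@H](O[Si](CC)(CC)CC)C=O | intermediate
37 | (2R)-2-{(2S,3R)-2-[(3S,4E)-6-bromo-2,4-dimethylhexa-1,4-dien-3-yl]-4-methylidene-5-oxo-3-(triethylsilyloxy)oxolan-3-yl}-2-(triethylsilyloxy)acetaldehyde; 5S,6S,7R,8R | BrC/C=C(\C)[C@H](C(=C)C)[C@@H]1OC(=O)C(=C)[C@]1(O[Si](CC)(CC)CC)[C@@H](O[Si](CC)(CC)CC)C=O | intermediate
38 | allylchromium dichloride from 37, trivalent chromium on C2 (not isolated) | Cl[Cr](Cl)C/C=C(\C)[C@H](C(=C)C)[C@@H]1OC(=O)C(=C)[C@]1(O[Si](CC)(CC)CC)[C@@H](O[Si](CC)(CC)CC)C=O | intermediate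
39 | 7,8-bis-O-triethylsilyl elemanolide with free C9 hydroxyl; 5S,6S,7R,8S,9R,10S | C=C[C@@]1(C)[C@H](C(=C)C)[C@@H]2OC(=O)C(=C)[C@]2(O[Si](CC)(CC)CC)[C@@H](O[Si](CC)(CC)CC)[C@@H]1O | intermediate
40 | angelic acid, (Z)-2-methylbut-2-enoic acid | C/C=C(/C)C(=O)O | starting material
41 | (Z)-2-methylbut-2-enoic 2,4,6-trichlorobenzoic anhydride (not isolated) | C/C=C(/C)C(=O)OC(=O)c1c(Cl)cc(Cl)cc1Cl | intermediate
42 | 9-O-angeloyl-7,8-bis-O-triethylsilyl elemanolide; 5S,6S,7R,8S,9R,10S | C=C[C@@]1(C)[C@H](C(=C)C)[C@@H]2OC(=O)C(=C)[C@]2(O[Si](CC)(CC)CC)[C@@H](O[Si](CC)(CC)CC)[C@@H]1OC(=O)/C(C)=C\C | intermediate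
43 | CNP0114166.3; 5S,6S,7S,8S,9R,10S | C=C[C@@]1(C)[C@H](C(=C)C)[C@@H]2OC(=O)C(=C)[C@]2(O)[C@@H](O)[C@@H]1OC(=O)/C(C)=C\C | target

**Summary**

Total step count: 26.
Longest linear sequence: 20 steps (steps 1, 2, 4–6 and 12–26 from L-erythrulose; the same length through steps 7–11 and 12–26 from the silylated butynol).

Steps most likely to fail:

- Step 24 (ring closure). The γ,γ-disubstituted allylchromium may lose its alkene geometry, or be protonated or coupled with itself, before it reaches the hindered aldehyde; this would erode the C9/C10 selectivity or leave the chain uncyclised. The fallback sets out from 35 and comes back at 39. 35 is acetylated (Ac2O, pyridine, CH2Cl2, 0 °C) to the allylic acetate aldehyde F1. With B2pin2 and Pd2(dba)3 (cat.) in DMSO at 40 °C the acetate is converted through a π-allylpalladium species into the allyl pinacolboronate F2, which is not isolated. F2 is configurationally stable and should add at once through C10 to the C9 aldehyde in a closed chair of the same shape, giving 39 after hydrolysis of the borate.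

- Step 12 (aldol). The stabilised boron dienolate may add too slowly to the α-quaternary, doubly silylated aldehyde, so that enolate decomposition or retro-aldol on work-up takes over. The fallback sets out from 18 and comes back at 24. 18 is coupled with (S)-4-benzyl-1,3-thiazolidine-2-thione (EDC·HCl, DMAP, CH2Cl2) to the N-acylthiazolidinethione F3. Its chlorotitanium enolate (TiCl4, i-Pr2NEt, N-methyl-2-pyrrolidinone, CH2Cl2, −78 °C), which activates the aldehyde more strongly, should add to 10 in the same syn sense to give adduct F4. The thione auxiliary of F4 is displaced directly with MeONHMe·HCl and imidazole to give 24.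

- Step 4 (C7 carbinol). Chelation may lose against the Felkin–Anh pathway or against enolisation of the ketone, giving poor facial selectivity at C7. The fallback sets out from 5 and comes back at 9, and it enters the two carbon substituents in the reverse order so that the Felkin–Anh preference becomes the wanted one. The vinyllithium from 5 is added to the N-methoxy-N-methylamide F5 (made from commercial methyl (S)-2,2-dimethyl-1,3-dioxolane-4-carboxylate with MeONHMe·HCl and i-PrMgCl) to give enone F6. 1,2-Addition of i-PrOMe2SiCH2MgCl in the presence of CeCl3 gives the silyl carbinol F7, and Tamao oxidation (H2O2, KF, KHCO3) gives the diol F8. Double silylation with Et3SiOTf and 2,6-lutidine returns to 9.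

Further compounds
F1 | step 24 | C2 allylic acetate with C9 aldehyde (acetate of 35) | CC(=O)OC/C=C(\C)[C@H](C(=C)C)[C@@H]1OC(=O)C(=C)[C@]1(O[Si](CC)(CC)CC)[C@@H](O[Si](CC)(CC)CC)C=O
F2 | step 24 | C2 allyl pinacolboronate with C9 aldehyde (not isolated) | CC1(C)OB(C/C=C(\C)[C@H](C(=C)C)[C@@H]2OC(=O)C(=C)[C@]2(O[Si](CC)(CC)CC)[C@@H](O[Si](CC)(CC)CC)C=O)OC1(C)C
F3 | step 12 | (S)-4-benzyl-3-[(E)-5-(4-methoxybenzyloxy)-3-methylpent-3-enoyl]-1,3-thiazolidine-2-thione | COc1ccc(COC/C=C(\C)CC(=O)N2[C@@H](Cc3ccccc3)CSC2=S)cc1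
F4 | step 12 | syn-aldol adduct of F3 and 10 (thiazolidinethione analogue of 23; 5S,6S,7R,8S) | COc1ccc(COC/C=C(\C)[C@H](C(=O)N2[C@@H](Cc3ccccc3)CSC2=S)[C@H](O)[C@](O[Si](CC)(CC)CC)(C(=C)CO[Si](C)(C)C(C)(C)C)[C@@H]2COC(C)(C)O2)cc1
F5 | step 4 | (S)-N-methoxy-N,2,2-trimethyl-1,3-dioxolane-4-carboxamide | CON(C)C(=O)[C@@H]1COC(C)(C)O1
F6 | step 4 | 2-[(tert-butyldimethylsilyloxy)methyl]-1-[(4S)-2,2-dimethyl-1,3-dioxolan-4-yl]prop-2-en-1-one | C=C(CO[Si](C)(C)C(C)(C)C)C(=O)[C@@H]1COC(C)(C)O1
F7 | step 4 | (7S,8S)-tertiary alcohol carrying C6 as CH2SiMe2(O-i-Pr) and C12 OTBS | C=C(CO[Si](C)(C)C(C)(C)C)[C@@](O)(C[Si](C)(C)OC(C)C)[C@@H]1COC(C)(C)O1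
F8 | step 4 | (2R)-3-[(tert-butyldimethylsilyloxy)methyl]-2-[(4S)-2,2-dimethyl-1,3-dioxolan-4-yl]but-3-ene-1,2-diol | C=C(CO[Si](C)(C)C(C)(C)C)[C@](CO)(O)[C@@H]1COC(C)(C)O1
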